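**Retrosynthetic overview**
1. Target 23 ← silyl ether 22 (last step frees the phenol) ← pyran closure (6-endo cycloisomerization) of the dearomatized alkynyl vinylogous acid 21.
2. 21 ← chlororesorcinol alkynyl aldehyde 10 + mixed acyl peroxide 20, by a new catalytic enantioselective acyloxylative dearomatization that makes the C7–O ester bond and the C7 stereocentre in one step.
3. 10 ← Sonogashira union of bromoresorcinol aldehyde 5 (from 2,6-dimethoxytoluene 1) with aryl alkyne 8 (from 6-methylsalicylaldehyde 6), then C5 chlorination.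
4. 20 ← (2E,4S)-acid 19 ← Evans methylation (sets C4′), then one-pot oxidation/Wittig olefination.
5. Ring order: both benzene rings are bought; the resorcinol ring is dearomatized in step 14, and the pyran ring is the only ring built, in step 15.

Assumption: the facial sense of the new step 14 can only be found by experiment; the ligand can be made from either enantiomer of pipecolic acid, and the one used is that which furnishes 21 as the (1R) isomer, checked against material from the known-chemistry fallback.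

Configuration of the target as read from the SMILES: C7 is S (the chlorine makes C6 outrank C8), the side chain is 2E,4S.

**Step 1**
Reactants: 1 1,3-dimethoxy-2-methylbenzene
Product: 3 5-bromo-1,3-dimethoxy-2-methylbenzene, via arylboronate 2 (not isolated)
Conditions: [Ir(OMe)(cod)]2 (1 mol%), 4,4′-di-tert-butyl-2,2′-bipyridine (2 mol%), B2pin2 (1.0 equiv), THF, 80 °C; then CuBr2 (3 equiv), MeOH/H2O 1:1, 80 °C
Reagents that add atoms: bis(pinacolato)diboron, CC1(C)OB(OC1(C)C)B1OC(C)(C)C(C)(C)O1 (boron unit of 2); copper dibromide CuBr2, [Cu+2].[Br-].[Br-] (Br of 3)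
Why: Iridium-catalysed C–H borylation is sterically governed and takes the only C–H flanked by two hydrogens (para to the methyl), and copper-mediated bromodeboronation converts the boronate in the same pot.

**Step 2**
Reactants: 3 5-bromo-1,3-dimethoxy-2-methylbenzene
Product: 4 6-bromo-2,4-dimethoxy-3-methylbenzaldehyde
Conditions: POCl3, DMF, 0 → 90 °C; then H2O
Reagents that add atoms: N,N-dimethylformamide, CN(C)C=O (formyl carbon); water, O (formyl oxygen)
Why: Vilsmeier–Haack formylation goes ortho/para to the two methoxy groups, and the two open positions are equivalent by symmetry.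

**Step 3**
Reactants: 4 6-bromo-2,4-dimethoxy-3-methylbenzaldehyde
Product: 5 6-bromo-2,4-dihydroxy-3-methylbenzaldehyde
Conditions: BBr3 (3 equiv), CH2Cl2, −78 °C → rt; then H2O
Reagents that add atoms: none
Why: Lewis-acid cleavage of both aryl methyl ethers by BBr3 leaves the aldehyde and the aryl bromide untouched.

**Step 4**
Reactants: 6 2-hydroxy-6-methylbenzaldehyde
Product: 7 2-methyl-6-[(triisopropylsilyl)oxy]benzaldehyde
Conditions: TIPSCl, imidazole, DMF, 40 °C
Reagents that add atoms: chlorotriisopropylsilane, CC(C)[Si](Cl)(C(C)C)C(C)C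
Why: Silylation masks the phenol, which would otherwise add to the alkyne (benzofuran formation) in steps 6 and 15.

**Step 5**
Reactants: 7 2-methyl-6-[(triisopropylsilyl)oxy]benzaldehyde
Product: 8 (2-ethynyl-3-methylphenoxy)triisopropylsilane
Conditions: Me3SiCHN2, n-BuLi, THF, −78 °C; then 7, −78 °C → rt; then H2O
Reagents that add atoms: (trimethylsilyl)diazomethane, C[Si](C)(C)C=[N+]=[N-]
Why: Colvin homologation (addition, Peterson elimination, loss of N2, 1,2-hydrogen shift of the alkylidene carbene) gives the terminal alkyne under conditions that spare the aryl silyl ether.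

**Step 6**
Reactants: 5 6-bromo-2,4-dihydroxy-3-methylbenzaldehyde; 8 (2-ethynyl-3-methylphenoxy)triisopropylsilane
Product: 9 2,4-dihydroxy-3-methyl-6-({2-methyl-6-[(triisopropylsilyl)oxy]phenyl}ethynyl)benzaldehyde
Conditions: Pd(PPh3)2Cl2 (5 mol%), CuI (10 mol%), Et3N, DMF, 60 °C
Reagents that add atoms: none
Why: Sonogashira coupling of the aldehyde-activated aryl bromide tolerates the free resorcinol hydroxyls, and neither hydroxyl sits next to the alkyne.

**Step 7**
Reactants: 9 2,4-dihydroxy-3-methyl-6-({2-methyl-6-[(triisopropylsilyl)oxy]phenyl}ethynyl)benzaldehyde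
Product: 10 5-chloro-2,4-dihydroxy-3-methyl-6-({2-methyl-6-[(triisopropylsilyl)oxy]phenyl}ethynyl)benzaldehyde
Conditions: NCS (1.05 equiv), MeCN, 0 °C → rt
Reagents that add atoms: N-chlorosuccinimide, O=C1CCC(=O)N1Cl
Why: Electrophilic aromatic chlorination takes the only free position of the far more electron-rich resorcinol ring, which installs the target's chlorine and blocks that carbon for step 14.

**Step 8**
Reactants: 11 (S)-4-benzyloxazolidin-2-one; 12 octanoyl chloride
Product: 13 (S)-4-benzyl-3-octanoyloxazolidin-2-one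
Conditions: n-BuLi, THF, −78 °C; then 12, −78 → 0 °C
Reagents that add atoms: none
Why: N-acylation of the lithiated oxazolidinone is a standard, clean imide formation.

**Step 9**
Reactants: 13 (S)-4-benzyl-3-octanoyloxazolidin-2-one
Product: 14 (S)-4-benzyl-3-[(S)-2-methyloctanoyl]oxazolidin-2-one
Conditions: NaN(SiMe3)2, THF, −78 °C; then MeI, −78 → −40 °C
Reagents that add atoms: iodomethane, CI
Why: Evans alkylation: the chelated Z-enolate is methylated on the face away from the benzyl group, which sets the (S) centre that becomes C4′.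

**Step 10**
Reactants: 14 (S)-4-benzyl-3-[(S)-2-methyloctanoyl]oxazolidin-2-one
Product: 15 (S)-2-methyloctan-1-ol
Conditions: LiBH4, H2O (1 equiv), Et2O, 0 °C
Reagents that add atoms: none
Why: Reductive cleavage of the imide gives the primary alcohol without epimerization and returns the auxiliary.

**Step 11**
Reactants: 15 (S)-2-methyloctan-1-ol; 16 ethyl 2-(triphenylphosphoranylidene)propanoate
Product: 18 ethyl (2E,4S)-2,4-dimethyldec-2-enoate, via (S)-2-methyloctanal 17 (not isolated)
Conditions: TEMPO (2,2,6,6-tetramethylpiperidin-1-oxyl, 10 mol%), PhI(OAc)2 (1.1 equiv), CH2Cl2, rt; then 16, rt → 40 °C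
Reagents that add atoms: none
Why: Oxoammonium oxidation followed by in-flask Wittig olefination with the stabilized ylide gives the E-trisubstituted enoate and traps the epimerizable aldehyde as it forms.

**Step 12**
Reactants: 18 ethyl (2E,4S)-2,4-dimethyldec-2-enoate
Product: 19 (2E,4S)-2,4-dimethyldec-2-enoic acid
Conditions: LiOH·H2O, THF/MeOH/H2O, 50 °C; then 1 M HCl
Reagents that add atoms: lithium hydroxide, [Li+].[OH-]
Why: Saponification leaves the alkene geometry and the γ-stereocentre unchanged.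

**Step 13**
Reactants: 19 (2E,4S)-2,4-dimethyldec-2-enoic acid
Product: 20 3-chlorobenzoyl (2E,4S)-2,4-dimethyldec-2-enoyl peroxide
Conditions: mCPBA (purified, acid-free, 1.0 equiv), DCC (1.05 equiv), CH2Cl2, −10 → 0 °C, dark; cold NaHCO3 wash
Reagents that add atoms: 3-chloroperbenzoic acid, OOC(=O)c1cccc(Cl)c1
Why: Carbodiimide activation of the acid and acyl transfer to the hydroperoxy oxygen of the peracid (Steglich-type coupling) gives the unsymmetrical diacyl peroxide, and the electron-poor enoate is not epoxidized at this temperature.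

**Step 14**
Reactants: 10 5-chloro-2,4-dihydroxy-3-methyl-6-({2-methyl-6-[(triisopropylsilyl)oxy]phenyl}ethynyl)benzaldehyde; 20 3-chlorobenzoyl (2E,4S)-2,4-dimethyldec-2-enoyl peroxide
Product: 21 (1R)-3-chloro-5-formyl-2-hydroxy-1-methyl-4-({2-methyl-6-[(triisopropylsilyl)oxy]phenyl}ethynyl)-6-oxocyclohexa-2,4-dien-1-yl (2E,4S)-2,4-dimethyldec-2-enoate
Conditions: Sc(OTf)3 (10 mol%), N,N′-dioxide ligand PiPr2 [1,3-propanediyl-bridged bis(pipecolic acid 2,6-diisopropylanilide) N,N′-dioxide] (11 mol%, of the enantiomeric series that gives 1R), 20 (1.2 equiv), 4 Å MS, CH2Cl2, −20 → 0 °C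
Reagents that add atoms: none
Why: Proposed new method: a catalytic enantioselective acyloxylative dearomatization in which the scandium–N,N′-dioxide complex binds the 2-hydroxy/formyl chelate of 10, the bound phenolate attacks through C3 (the methyl-bearing carbon between the two oxygens, the only open nucleophilic carbon because C5 carries chlorine) on the peroxide oxygen that bears the enoyl group in an SN2 displacement at oxygen with the better leaving group 3-chlorobenzoate departing, and the anilide walls of the ligand shield one face of the chelated arene so that the quaternary C–O centre (C7 of the target) is set under catalyst control; the closest known reactions are the Sc(OTf)3/N,N′-dioxide-catalysed hydroxylative dearomatization of 2-naphthols with oxaziridines, the catalytic asymmetric α-benzoyloxylation of β-dicarbonyls and oxindoles with dibenzoyl peroxide, and the Wessely ortho-acyloxylation of phenols.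

**Step 15**
Reactants: 21 (1R)-3-chloro-5-formyl-2-hydroxy-1-methyl-4-({2-methyl-6-[(triisopropylsilyl)oxy]phenyl}ethynyl)-6-oxocyclohexa-2,4-dien-1-yl (2E,4S)-2,4-dimethyldec-2-enoate
Product: 22 (7S)-5-chloro-7-methyl-3-{2-methyl-6-[(triisopropylsilyl)oxy]phenyl}-6,8-dioxo-7,8-dihydro-6H-isochromen-7-yl (2E,4S)-2,4-dimethyldec-2-enoate
Conditions: Ph3PAuNTf2 (5 mol%), CH2Cl2, 0 °C → rt
Reagents that add atoms: none
Why: Gold-catalysed 6-endo-dig cycloisomerization puts the enolized formyl oxygen on the aryl-bearing alkyne carbon to close the pyran ring, the quaternary centre is untouched, and its label changes from 1R to 7S only because the ranking of its two ring neighbours changes.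

**Step 16**
Reactants: 22 (7S)-5-chloro-7-methyl-3-{2-methyl-6-[(triisopropylsilyl)oxy]phenyl}-6,8-dioxo-7,8-dihydro-6H-isochromen-7-yl (2E,4S)-2,4-dimethyldec-2-enoate
Product: 23 (7S)-5-chloro-3-(2-hydroxy-6-methylphenyl)-7-methyl-6,8-dioxo-7,8-dihydro-6H-isochromen-7-yl (2E,4S)-2,4-dimethyldec-2-enoate
Conditions: HF·pyridine, THF, 0 °C → rt
Reagents that add atoms: none
Why: Acidic fluoride desilylation of the aryl silyl ether avoids the bases and nucleophilic amines that attack the azaphilone core and the tertiary ester.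

**Compound list**
1 | 1,3-dimethoxy-2-methylbenzene (2,6-dimethoxytoluene) | COc1cccc(OC)c1C | starting material
2 | 2-(3,5-dimethoxy-4-methylphenyl)-4,4,5,5-tetramethyl-1,3,2-dioxaborolane | COc1cc(B2OC(C)(C)C(C)(C)O2)cc(OC)c1C | intermediate
3 | 5-bromo-1,3-dimethoxy-2-methylbenzene | COc1cc(Br)cc(OC)c1C | intermediate
4 | 6-bromo-2,4-dimethoxy-3-methylbenzaldehyde | O=Cc1c(OC)c(C)c(OC)cc1Br | intermediate
5 | 6-bromo-2,4-dihydroxy-3-methylbenzaldehyde | O=Cc1c(O)c(C)c(O)cc1Br | intermediate
6 | 2-hydroxy-6-methylbenzaldehyde | Cc1cccc(O)c1C=O | starting material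
7 | 2-methyl-6-[(triisopropylsilyl)oxy]benzaldehyde | Cc1cccc(O[Si](C(C)C)(C(C)C)C(C)C)c1C=O | intermediate
8 | (2-ethynyl-3-methylphenoxy)triisopropylsilane | C#Cc1c(C)cccc1O[Si](C(C)C)(C(C)C)C(C)C | intermediate
9 | 2,4-dihydroxy-3-methyl-6-({2-methyl-6-[(triisopropylsilyl)oxy]phenyl}ethynyl)benzaldehyde | O=Cc1c(O)c(C)c(O)cc1C#Cc1c(C)cccc1O[Si](C(C)C)(C(C)C)C(C)C | intermediate
10 | 5-chloro-2,4-dihydroxy-3-methyl-6-({2-methyl-6-[(triisopropylsilyl)oxy]phenyl}ethynyl)benzaldehyde | O=Cc1c(O)c(C)c(O)c(Cl)c1C#Cc1c(C)cccc1O[Si](C(C)C)(C(C)C)C(C)C | intermediate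
11 | (S)-4-benzyloxazolidin-2-one | O=C1N[C@@H](Cc2ccccc2)CO1 | starting material
12 | octanoyl chloride | CCCCCCCC(=O)Cl | starting material
13 | (S)-4-benzyl-3-octanoyloxazolidin-2-one | CCCCCCCC(=O)N1[C@@H](Cc2ccccc2)COC1=O | intermediate
14 | (S)-4-benzyl-3-[(S)-2-methyloctanoyl]oxazolidin-2-one | CCCCCC[C@H](C)C(=O)N1[C@@H](Cc2ccccc2)COC1=O | intermediate
15 | (S)-2-methyloctan-1-ol | CCCCCC[C@H](C)CO | intermediate
16 | ethyl 2-(triphenylphosphoranylidene)propanoate | CCOC(=O)C(C)=P(c1ccccc1)(c1ccccc1)c1ccccc1 | starting material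
17 | (S)-2-methyloctanal | CCCCCC[C@H](C)C=O | intermediate
18 | ethyl (2E,4S)-2,4-dimethyldec-2-enoate | CCCCCC[C@H](C)/C=C(\C)C(=O)OCC | intermediate
19 | (2E,4S)-2,4-dimethyldec-2-enoic acid | CCCCCC[C@H](C)/C=C(\C)C(=O)O | intermediate
20 | 3-chlorobenzoyl (2E,4S)-2,4-dimethyldec-2-enoyl peroxide | CCCCCC[C@H](C)/C=C(\C)C(=O)OOC(=O)c1cccc(Cl)c1 | intermediate
21 | (1R)-3-chloro-5-formyl-2-hydroxy-1-methyl-4-({2-methyl-6-[(triisopropylsilyl)oxy]phenyl}ethynyl)-6-oxocyclohexa-2,4-dien-1-yl (2E,4S)-2,4-dimethyldec-2-enoate | CCCCCC[C@H](C)/C=C(\C)C(=O)O[C@@]1(C)C(=O)C(C=O)=C(C#Cc2c(C)cccc2O[Si](C(C)C)(C(C)C)C(C)C)C(Cl)=C1O | intermediate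
22 | (7S)-5-chloro-7-methyl-3-{2-methyl-6-[(triisopropylsilyl)oxy]phenyl}-6,8-dioxo-7,8-dihydro-6H-isochromen-7-yl (2E,4S)-2,4-dimethyldec-2-enoate | CCCCCC[C@H](C)/C=C(\C)C(=O)O[C@@]1(C)C(=O)C2=COC(c3c(C)cccc3O[Si](C(C)C)(C(C)C)C(C)C)=CC2=C(Cl)C1=O | intermediate
23 | (7S)-5-chloro-3-(2-hydroxy-6-methylphenyl)-7-methyl-6,8-dioxo-7,8-dihydro-6H-isochromen-7-yl (2E,4S)-2,4-dimethyldec-2-enoate | CCCCCC[C@H](C)/C=C(\C)C(=O)O[C@@]1(C)C(=O)C2=COC(c3c(C)cccc3O)=CC2=C(Cl)C1=O | target

**Totals**
Total steps: 16. Longest linear sequence: 9 steps (steps 8 to 16, from 11).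

**Steps most likely to fail**

Step 14 (the proposed new acyloxylation). It may give O-acylation, transfer of the 3-chlorobenzoyloxy group, low ee, or stall because 21 binds scandium. The fallback uses known chemistry only; it sets out from 9 and comes back at 22. Compound 9 is hydroxylated with the complex preformed from [Cu(MeCN)4]PF6, (−)-sparteine and O2 (CH2Cl2, −78 → −10 °C, iPr2NEt, 4-(dimethylamino)pyridine), the reagent known to give the 7R des-chloro series, to the (5R)-hydroxy vinylogous acid F1. F1 is closed in KH2PO4/K2HPO4 buffer (pH 7)/MeCN to the (7R)-7-hydroxy azaphilone F2. Acid 19 is converted with oxalyl chloride and catalytic DMF into the acid chloride F3, which acylates the tertiary alcohol of F2 (Et3N, 4-(dimethylamino)pyridine, CH2Cl2) to the des-chloro ester F4. NCS in MeCN then chlorinates C5 to give 22; the label changes from 7R to 7S only because chlorine reverses the ranking of C6 and C8.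

Step 15 (gold cycloisomerization of the acyloxy vinylogous acid). It may give 5-exo closure or acyl migration. The fallback reverses the order of events, closing the pyran ring before oxygenation; it sets out from 10 and comes back at 22. Compound 10 is cyclized with Au(OAc)3 (5 mol%) in 1,2-dichloroethane/CF3CO2H to the 2-benzopyrylium trifluoroacetate F5. F5 is oxidized in the same flask with 2-iodoxybenzoic acid and Bu4NI to the racemic 7-hydroxy azaphilone F6. F6 is acylated with the acid chloride F3 (made from 19 as above; Et3N, 4-(dimethylamino)pyridine, CH2Cl2) to 22 and its C7 epimer F7, which are separated by chromatography since they are diastereomers.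

Step 13 (mixed diacyl peroxide). It may carry bis(3-chlorobenzoyl) peroxide or residual peracid, or disproportionate, and so feed the wrong acyloxy group or a Dakin oxidant into step 14. The fallback replaces the mixed reagent by a symmetrical one that can transfer only the wanted acyloxy group; it sets out from 19 and comes back at 21. Acid 19 (2 equiv) is coupled with H2O2 (urea–H2O2 adduct) and DCC in CH2Cl2 at 0 °C to the symmetrical bis[(2E,4S)-2,4-dimethyldec-2-enoyl] peroxide F8, which is used with 10 under the step 14 conditions to give 21 while one equivalent of 19 is released and recovered.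

**Further compounds**
F1 | step 14 | (5R)-4,5-dihydroxy-5-methyl-2-({2-methyl-6-[(triisopropylsilyl)oxy]phenyl}ethynyl)-6-oxocyclohexa-1,3-diene-1-carbaldehyde | O[C@@]1(C)C(=O)C(C=O)=C(C#Cc2c(C)cccc2O[Si](C(C)C)(C(C)C)C(C)C)C=C1O
F2 | step 14 | (7R)-7-hydroxy-7-methyl-3-{2-methyl-6-[(triisopropylsilyl)oxy]phenyl}-6H-isochromene-6,8(7H)-dione | O[C@@]1(C)C(=O)C2=COC(c3c(C)cccc3O[Si](C(C)C)(C(C)C)C(C)C)=CC2=CC1=O
F3 | step 14 | (2E,4S)-2,4-dimethyldec-2-enoyl chloride | CCCCCC[C@H](C)/C=C(\C)C(Cl)=O
F4 | step 14 | (7R)-7-methyl-3-{2-methyl-6-[(triisopropylsilyl)oxy]phenyl}-6,8-dioxo-7,8-dihydro-6H-isochromen-7-yl (2E,4S)-2,4-dimethyldec-2-enoate | CCCCCC[C@H](C)/C=C(\C)C(=O)O[C@@]1(C)C(=O)C2=COC(c3c(C)cccc3O[Si](C(C)C)(C(C)C)C(C)C)=CC2=CC1=O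
F5 | step 15 | 5-chloro-6,8-dihydroxy-7-methyl-3-{2-methyl-6-[(triisopropylsilyl)oxy]phenyl}isochromenylium trifluoroacetate | Cc1c(O)c(Cl)c2cc(-c3c(C)cccc3O[Si](C(C)C)(C(C)C)C(C)C)[o+]cc2c1O.[O-]C(=O)C(F)(F)F
F6 | step 15 | racemic 5-chloro-7-hydroxy-7-methyl-3-{2-methyl-6-[(triisopropylsilyl)oxy]phenyl}-6H-isochromene-6,8(7H)-dione | CC1(O)C(=O)C2=COC(c3c(C)cccc3O[Si](C(C)C)(C(C)C)C(C)C)=CC2=C(Cl)C1=O
F7 | step 15 | (7R)-5-chloro-7-methyl-3-{2-methyl-6-[(triisopropylsilyl)oxy]phenyl}-6,8-dioxo-7,8-dihydro-6H-isochromen-7-yl (2E,4S)-2,4-dimethyldec-2-enoate (C7 epimer of 22) | CCCCCC[C@H](C)/C=C(\C)C(=O)O[C@]1(C)C(=O)C2=COC(c3c(C)cccc3O[Si](C(C)C)(C(C)C)C(C)C)=CC2=C(Cl)C1=O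
F8 | step 13 | bis[(2E,4S)-2,4-dimethyldec-2-enoyl] peroxide | CCCCCC[C@H](C)/C=C(\C)C(=O)OOC(=O)/C(C)=C/[C@@H](C)CCCCCC
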